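**Plan**

- Numbering: C1 = prenylated bridgehead bonded to the CMe2 carbon C8; C2–C3–C4 = enolised β-diketone with the aroyl group on C3; C5 = second prenylated bridgehead; C6 = ring CH2; C7 = geranyl-bearing CH; C9 = bridging ketone. Ring A = C1–C2–C3–C4–C5–C9, ring B = C1–C8–C7–C6–C5–C9.
- Cuts, in retrosynthetic order: C3–C(aroyl); C6'=C7' and C4'–C5' of the geranyl chain (back to a C7–CH2CO2Me arm); the C5 prenyl alkene (back to a but-2-enoate arm); C7–C8 of ring B; C1–CH2 of the C1 prenyl; C1=C8 (acetone); both C5–C6 bonds; the arene.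
- Enabling feature: C8 is a gem-dimethyl carbon on quaternary C1, which is the tertiary radical formed when a hydrogen atom adds to a C1 isopropenyl group. C7 lies β to the ester of a but-2-enoate arm on C5. Since C5 carries two such arms, ring B can close through C7–C8 onto whichever arm is cis to C8.
- Forward order: ring A comes from 1,3-dimethoxybenzene (Birch reduction, double alkylation at C5, oxidation). C1 is then built (isopropylidene, prenyl), the C5 arms become enoates, ring B is closed, and the C5 prenyl, C7 geranyl and C3 aroyl groups are finished last.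
- Stereochemistry: C1 from an enantioselective phase-transfer prenylation; C5 and C7 from the ring closure (arm selection, chair-like transition state with the C7 arm exo); the geranyl E-alkene from a Johnson–Claisen rearrangement.

Key step: step 9

Remark: β-dicarbonyl compounds are drawn as one tautomer; metalated forms of numbered compounds (carbanions, enolates, alkoxides before work-up) and radicals are described in the Why lines and carry no number of their own.

**Route**

Step 1
Reactants: 1 1,3-dimethoxybenzene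
Product: 2 1,5-dimethoxycyclohexa-1,4-diene
Conditions: Li, liquid NH3, t-BuOH, THF, −78 to −33 °C
Reagents that add atoms: none
Why: Birch reduction of the resorcinol diether leaves both enol ethers in place and puts the two sp3 carbons between the methoxy-bearing carbons (future C5) and opposite to it (future C2).

Step 2
Reactants: 2 1,5-dimethoxycyclohexa-1,4-diene; 3 tert-butyl(2-iodoethoxy)dimethylsilane
Product: 5 6,6-bis(2-{[tert-butyl(dimethyl)silyl]oxy}ethyl)-1,5-dimethoxycyclohexa-1,4-diene, via monoalkylated diene 4 (not isolated)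
Conditions: t-BuLi (1.05 equiv), THF/HMPA, −78 °C, then 3 (1.0 equiv); t-BuLi (1.1 equiv), −78 °C, then 3 (1.2 equiv), −78 °C to rt
Reagents that add atoms: tert-butyl(2-iodoethoxy)dimethylsilane 3, CC(C)(C)[Si](C)(C)OCCI
Why: Deprotonation of the CH2 flanked by both enol ethers gives a pentadienyllithium that is alkylated at its central carbon (SN2 on the primary iodide), and a second cycle makes quaternary C5 with two identical, alkene-free two-carbon arms (the future C6–C7 units).

Step 3
Reactants: 5 6,6-bis(2-{[tert-butyl(dimethyl)silyl]oxy}ethyl)-1,5-dimethoxycyclohexa-1,4-diene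
Product: 6 4,4-bis(2-{[tert-butyl(dimethyl)silyl]oxy}ethyl)-3,5-dimethoxycyclohexa-2,5-dien-1-one
Conditions: t-BuOOH (in decane, 5 equiv), Rh2(caprolactamate)4 (1 mol%), K2CO3 (0.5 equiv), CH2Cl2, rt
Reagents that add atoms: tert-butyl hydroperoxide, CC(C)(C)OO
Why: Radical bis-allylic C–H oxidation by tert-butylperoxyl (the standard conversion of Birch-type 1,4-dienes into cyclohexa-2,5-dienones) turns the only ring CH2 into the C2 carbonyl; the carbonate buffer protects the enol ethers.

Step 4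
Reactants: 6 4,4-bis(2-{[tert-butyl(dimethyl)silyl]oxy}ethyl)-3,5-dimethoxycyclohexa-2,5-dien-1-one
Product: 7 4,4-bis(2-{[tert-butyl(dimethyl)silyl]oxy}ethyl)-3-hydroxy-5-methoxycyclohexa-2,5-dien-1-one
Conditions: LiCl (5 equiv), DMF, 120 °C; then 1 M HCl, 0 °C
Reagents that add atoms: none
Why: Nucleophilic O-demethylation of a vinylogous methyl ester (SN2 by chloride at the methyl carbon) stops after one methoxy group because the product is a vinylogous carboxylate, and the symmetry of 6 removes any regiochemical question; this frees the C1 position between C9 and C2 as a 1,3-dicarbonyl carbon.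

Step 5
Reactants: 7 4,4-bis(2-{[tert-butyl(dimethyl)silyl]oxy}ethyl)-3-hydroxy-5-methoxycyclohexa-2,5-dien-1-one; 8 acetone
Product: 10 6,6-bis(2-{[tert-butyl(dimethyl)silyl]oxy}ethyl)-5-methoxy-2-(propan-2-ylidene)cyclohex-4-ene-1,3-dione, via Mannich adduct 9 (not isolated)
Conditions: acetone (solvent), pyrrolidine (20 mol%), AcOH (20 mol%), 4 Å molecular sieves, 50 °C
Reagents that add atoms: acetone 8, CC(C)=O
Why: Knoevenagel condensation of an acidic cyclic 1,3-dicarbonyl compound with a ketone through the pyrrolidinium iminium ion (Mannich addition at C1, then loss of the amine) attaches C8 with its two methyl groups; the product may tautomerise to the 2-isopropenyl enol, and both forms give the same enolate.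

Step 6
Reactants: 10 6,6-bis(2-{[tert-butyl(dimethyl)silyl]oxy}ethyl)-5-methoxy-2-(propan-2-ylidene)cyclohex-4-ene-1,3-dione; 11 prenyl bromide
Product: 12 (2R)-6,6-bis(2-{[tert-butyl(dimethyl)silyl]oxy}ethyl)-5-methoxy-2-(3-methylbut-2-en-1-yl)-2-(prop-1-en-2-yl)cyclohex-4-ene-1,3-dione
Conditions: 11 (1.5 equiv), Cs2CO3 (solid, 2 equiv), chiral N-spiro binaphthyl-derived quaternary ammonium bromide bearing 3,4,5-trifluorophenyl groups (2 mol%, antipode chosen to give 2R), toluene, 0 °C
Reagents that add atoms: prenyl bromide 11, CC(C)=CCBr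
Why: Enantioselective phase-transfer alkylation of a 2-substituted cyclic 1,3-dicarbonyl enolate: the cross-conjugated dienolate is prenylated at its α-carbon C1 (deconjugative alkylation, leaving the isopropenyl group) inside the chiral ammonium ion pair, which has to tell the C9/C5 flank from the C2/C3/C4 flank and thereby shields one of the two enantiotopic faces, so that C1 should be set as R.

Step 7
Reactants: 12 (2R)-6,6-bis(2-{[tert-butyl(dimethyl)silyl]oxy}ethyl)-5-methoxy-2-(3-methylbut-2-en-1-yl)-2-(prop-1-en-2-yl)cyclohex-4-ene-1,3-dione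
Product: 13 (2R)-6,6-bis(2-hydroxyethyl)-5-methoxy-2-(3-methylbut-2-en-1-yl)-2-(prop-1-en-2-yl)cyclohex-4-ene-1,3-dione
Conditions: HF·pyridine, pyridine, THF, 0 °C to rt
Reagents that add atoms: none
Why: Fluoride cleavage of the two primary silyl ethers under pyridine-buffered conditions should leave the vinylogous ester, the non-enolisable diketone and both alkenes untouched and avoids acid-catalysed attack of the new hydroxyl groups on C4.

Step 8
Reactants: 13 (2R)-6,6-bis(2-hydroxyethyl)-5-methoxy-2-(3-methylbut-2-en-1-yl)-2-(prop-1-en-2-yl)cyclohex-4-ene-1,3-dione; 14 methyl (triphenylphosphoranylidene)acetate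
Product: 16 dimethyl (2E,2'E)-4,4'-[(5R)-2-methoxy-5-(3-methylbut-2-en-1-yl)-4,6-dioxo-5-(prop-1-en-2-yl)cyclohex-2-ene-1,1-diyl]bis(but-2-enoate), via dialdehyde 15 (not isolated)
Conditions: Dess–Martin periodinane (2.4 equiv), pyridine, CH2Cl2, 0 °C; then 14 (3 equiv), rt
Reagents that add atoms: methyl (triphenylphosphoranylidene)acetate 14, COC(=O)C=P(c1ccccc1)(c1ccccc1)c1ccccc1
Why: Dess–Martin oxidation followed in the same flask by Wittig olefination with a stabilised ylide should give both (E)-enoate arms; they are introduced only now, when C1 is quaternary and no enolate remains that could add to them, and without any metathesis on a gem-dialkenyl C5.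

Step 9
Reactants: 16 dimethyl (2E,2'E)-4,4'-[(5R)-2-methoxy-5-(3-methylbut-2-en-1-yl)-4,6-dioxo-5-(prop-1-en-2-yl)cyclohex-2-ene-1,1-diyl]bis(but-2-enoate)
Product: 17 methyl (2E)-4-[(1R,5S,7S)-4-methoxy-7-(2-methoxy-2-oxoethyl)-8,8-dimethyl-1-(3-methylbut-2-en-1-yl)-2,9-dioxobicyclo[3.3.1]non-3-en-5-yl]but-2-enoate
Conditions: Fe(acac)3 (30 mol%), PhSiH3 (2.5 equiv), EtOH/HOCH2CH2OH (5:1), 5 mM, Ar, 40 °C
Reagents that add atoms: none
Why: The iron hydride formed from Fe(acac)3 and PhSiH3 transfers a hydrogen atom to the CH2 terminus of the isopropenyl group, the tertiary C8 radical adds to the β-carbon C7 of an enoate arm, and the ester-stabilised radical is reduced and protonated by ethanol; this is a metal-hydride hydrogen-atom-transfer reductive olefin coupling in its intramolecular Giese form. Ring B (C1–C8–C7–C6–C5–C9) closes 6-exo-trig. C5 becomes stereogenic by selection between its two identical arms: only the arm on the face of ring A that carries C8 can reach the radical, so the C1 configuration from step 6 fixes C5. C7 is set in a chair-like transition state in which the CH–CO2Me end of the alkene lies pseudo-equatorial, away from the C2–C3–C4 bridge, which places the acetate arm exo. The step needs hydrogen-atom transfer to the 1,1-disubstituted alkene and not to the trisubstituted prenyl alkene, which the unhindered terminal CH2 should secure (the enoates are acceptors, not hydrogen-atom acceptors). It also needs ring closure to outrun 1,2-acyl migration or reduction of the C8 radical, which is favoured by polarity matching of the nucleophilic radical with the enoate, by the quaternary centres at C1 and C5 and by high dilution.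

Step 10
Reactants: 17 methyl (2E)-4-[(1R,5S,7S)-4-methoxy-7-(2-methoxy-2-oxoethyl)-8,8-dimethyl-1-(3-methylbut-2-en-1-yl)-2,9-dioxobicyclo[3.3.1]non-3-en-5-yl]but-2-enoate; 18 2-methylbut-2-ene
Product: 19 methyl 2-[(1R,5S,7S)-4-methoxy-8,8-dimethyl-1,5-bis(3-methylbut-2-en-1-yl)-2,9-dioxobicyclo[3.3.1]non-3-en-7-yl]acetate
Conditions: RuCl2(H2IMes)(=CH–C6H4-2-Oi-Pr) (second-generation Hoveyda–Grubbs catalyst, 10 mol%), 18/CH2Cl2 (1:1), 40 °C, sealed tube
Reagents that add atoms: 2-methylbut-2-ene 18, CC=C(C)C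
Why: Olefin cross metathesis in which the ruthenium ethylidene opens the spare enoate at its β-carbon (the reverse of the familiar crotonate cross metathesis) and the C5-bound alkylidene is capped by 2-methylbut-2-ene as in the usual allyl-to-prenyl exchange, driven by the large excess of the volatile partner; the C1 prenyl group can only exchange degenerately.

Step 11
Reactants: 19 methyl 2-[(1R,5S,7S)-4-methoxy-8,8-dimethyl-1,5-bis(3-methylbut-2-en-1-yl)-2,9-dioxobicyclo[3.3.1]non-3-en-7-yl]acetate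
Product: 20 2-[(1R,5S,7S)-4-methoxy-8,8-dimethyl-1,5-bis(3-methylbut-2-en-1-yl)-2,9-dioxobicyclo[3.3.1]non-3-en-7-yl]acetaldehyde
Conditions: i-Bu2AlH (1.1 equiv), CH2Cl2, −78 °C; then MeOH, H2O
Reagents that add atoms: none
Why: Partial ester reduction with diisobutylaluminium hydride (the aluminium hemiacetal persists at −78 °C) should be chemoselective for the unhindered methyl ester, since the C9 ketone lies between two quaternary carbons and the C2 carbonyl is a deactivated vinylogous ester next to quaternary C1.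

Step 12
Reactants: 20 2-[(1R,5S,7S)-4-methoxy-8,8-dimethyl-1,5-bis(3-methylbut-2-en-1-yl)-2,9-dioxobicyclo[3.3.1]non-3-en-7-yl]acetaldehyde; 21 isopropenylmagnesium bromide
Product: 22 (1R,5S,7S)-7-(2-hydroxy-3-methylbut-3-en-1-yl)-4-methoxy-8,8-dimethyl-1,5-bis(3-methylbut-2-en-1-yl)bicyclo[3.3.1]non-3-ene-2,9-dione (both carbinol epimers)
Conditions: 21 (1.2 equiv), THF, −78 °C; then H2O
Reagents that add atoms: isopropenylmagnesium bromide 21, CC(=C)[Mg]Br
Why: Grignard addition takes place at the aldehyde, by far the most electrophilic carbonyl; the new carbinol centre is not controlled and need not be, because it is removed in step 13.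

Step 13
Reactants: 22 (1R,5S,7S)-7-(2-hydroxy-3-methylbut-3-en-1-yl)-4-methoxy-8,8-dimethyl-1,5-bis(3-methylbut-2-en-1-yl)bicyclo[3.3.1]non-3-ene-2,9-dione; 23 trimethyl orthoacetate
Product: 26 methyl (4E)-6-[(1R,5S,7R)-4-methoxy-8,8-dimethyl-1,5-bis(3-methylbut-2-en-1-yl)-2,9-dioxobicyclo[3.3.1]non-3-en-7-yl]-4-methylhex-4-enoate, via mixed orthoester 24 (not isolated), via ketene acetal 25 (not isolated)
Conditions: 23 (excess), EtCO2H (10 mol%), 110 °C, MeOH distilled off
Reagents that add atoms: trimethyl orthoacetate 23, CC(OC)(OC)OC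
Why: Johnson–Claisen rearrangement: the [3,3] shift of the ketene acetal through a chair transition state with the C1' substituent equatorial should give the trisubstituted alkene with the E geometry of the geranyl chain from either carbinol epimer, and the methyl orthoester keeps any alkoxy exchange at C4 degenerate.

Step 14
Reactants: 26 methyl (4E)-6-[(1R,5S,7R)-4-methoxy-8,8-dimethyl-1,5-bis(3-methylbut-2-en-1-yl)-2,9-dioxobicyclo[3.3.1]non-3-en-7-yl]-4-methylhex-4-enoate
Product: 27 (4E)-6-[(1R,5S,7R)-4-methoxy-8,8-dimethyl-1,5-bis(3-methylbut-2-en-1-yl)-2,9-dioxobicyclo[3.3.1]non-3-en-7-yl]-4-methylhex-4-enal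
Conditions: i-Bu2AlH (1.1 equiv), CH2Cl2, −78 °C; then MeOH, H2O
Reagents that add atoms: none
Why: The same low-temperature partial ester reduction as in step 11, with the same basis for chemoselectivity over the hindered ketone and the vinylogous ester.

Step 15
Reactants: 27 (4E)-6-[(1R,5S,7R)-4-methoxy-8,8-dimethyl-1,5-bis(3-methylbut-2-en-1-yl)-2,9-dioxobicyclo[3.3.1]non-3-en-7-yl]-4-methylhex-4-enal; 28 isopropyltriphenylphosphonium iodide
Product: 29 (1R,5S,7R)-7-[(2E)-3,7-dimethylocta-2,6-dien-1-yl]-4-methoxy-8,8-dimethyl-1,5-bis(3-methylbut-2-en-1-yl)bicyclo[3.3.1]non-3-ene-2,9-dione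
Conditions: 28 (1.5 equiv), n-BuLi (1.4 equiv), THF, 0 °C; then 27, −78 °C to rt
Reagents that add atoms: isopropyltriphenylphosphonium iodide 28, CC(C)[P+](c1ccccc1)(c1ccccc1)c1ccccc1.[I-]
Why: Wittig olefination with the non-stabilised isopropylidene ylide reacts only at the aldehyde and completes the geranyl chain; the new alkene has two identical methyl groups and therefore no geometry to control.

Step 16
Reactants: 30 3,4-dihydroxybenzoic acid
Product: 31 tert-butyl(dimethyl)silyl 3,4-bis{[tert-butyl(dimethyl)silyl]oxy}benzoate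
Conditions: TBSCl (3.5 equiv), imidazole, DMF, rt
Reagents that add atoms: tert-butyldimethylsilyl chloride, CC(C)(C)[Si](C)(C)Cl
Why: Imidazole-promoted silylation protects both phenols and converts the acid into its silyl ester in one operation.

Step 17
Reactants: 31 tert-butyl(dimethyl)silyl 3,4-bis{[tert-butyl(dimethyl)silyl]oxy}benzoate
Product: 32 3,4-bis{[tert-butyl(dimethyl)silyl]oxy}benzoyl chloride
Conditions: (COCl)2, DMF (cat.), CH2Cl2, 0 °C to rt
Reagents that add atoms: oxalyl chloride, O=C(Cl)C(=O)Cl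
Why: Silyl esters are converted directly into acid chlorides by the chloroiminium (Vilsmeier-type) reagent under neutral conditions, so the aryl silyl ethers survive.

Step 18
Reactants: 29 (1R,5S,7R)-7-[(2E)-3,7-dimethylocta-2,6-dien-1-yl]-4-methoxy-8,8-dimethyl-1,5-bis(3-methylbut-2-en-1-yl)bicyclo[3.3.1]non-3-ene-2,9-dione; 32 3,4-bis{[tert-butyl(dimethyl)silyl]oxy}benzoyl chloride
Product: 33 (1S,5S,7R)-3-(3,4-bis{[tert-butyl(dimethyl)silyl]oxy}benzoyl)-7-[(2E)-3,7-dimethylocta-2,6-dien-1-yl]-4-methoxy-8,8-dimethyl-1,5-bis(3-methylbut-2-en-1-yl)bicyclo[3.3.1]non-3-ene-2,9-dione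
Conditions: 2,2,6,6-tetramethylpiperidine, n-BuLi, THF, 0 °C (gives LiTMP); 29, −78 °C; then 32, −78 to 0 °C
Reagents that add atoms: 3,4-bis{[tert-butyl(dimethyl)silyl]oxy}benzoyl chloride 32, ClC(=O)c1ccc(O[Si](C)(C)C(C)(C)C)c(O[Si](C)(C)C(C)(C)C)c1
Why: α-Lithiation of the vinylogous ester at the vinylic C3–H (the only acidic C–H, since C1 and C5 are quaternary) and acylation of the vinyllithium with the aroyl chloride is the established way to put a C3 aroyl group on bicyclic vinylogous esters of this family; the descriptor at C1 changes to S only because the CIP priorities change, not the configuration.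

Step 19
Reactants: 33 (1S,5S,7R)-3-(3,4-bis{[tert-butyl(dimethyl)silyl]oxy}benzoyl)-7-[(2E)-3,7-dimethylocta-2,6-dien-1-yl]-4-methoxy-8,8-dimethyl-1,5-bis(3-methylbut-2-en-1-yl)bicyclo[3.3.1]non-3-ene-2,9-dione
Product: 35 oblongifolin B, via catechol methyl enol ether 34 (not isolated)
Conditions: LiOH·H2O (excess), dioxane/H2O (degassed, Ar), rt then 90 °C; then 1 M HCl, 0 °C
Reagents that add atoms: lithium hydroxide, [Li+].[OH-]
Why: Hydroxide first cleaves the two aryl silyl ethers at silicon and then replaces the C4 methoxy group by addition–elimination on the doubly activated enol ether (vinylogous ester saponification), which after acidification gives the enolised β-triketone; exclusion of oxygen protects the catecholate.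

**Compound list**

1 | 1,3-dimethoxybenzene | COc1cccc(OC)c1 | starting material
2 | 1,5-dimethoxycyclohexa-1,4-diene | COC1=CCC=C(OC)C1 | intermediate
3 | tert-butyl(2-iodoethoxy)dimethylsilane | CC(C)(C)[Si](C)(C)OCCI | starting material
4 | 6-(2-{[tert-butyl(dimethyl)silyl]oxy}ethyl)-1,5-dimethoxycyclohexa-1,4-diene (monoalkylated diene, not isolated) | COC1=CCC=C(OC)C1CCO[Si](C)(C)C(C)(C)C | intermediate
5 | 6,6-bis(2-{[tert-butyl(dimethyl)silyl]oxy}ethyl)-1,5-dimethoxycyclohexa-1,4-diene | COC1=CCC=C(OC)C1(CCO[Si](C)(C)C(C)(C)C)CCO[Si](C)(C)C(C)(C)C | intermediate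
6 | 4,4-bis(2-{[tert-butyl(dimethyl)silyl]oxy}ethyl)-3,5-dimethoxycyclohexa-2,5-dien-1-one | COC1=CC(=O)C=C(OC)C1(CCO[Si](C)(C)C(C)(C)C)CCO[Si](C)(C)C(C)(C)C | intermediate
7 | 4,4-bis(2-{[tert-butyl(dimethyl)silyl]oxy}ethyl)-3-hydroxy-5-methoxycyclohexa-2,5-dien-1-one (enol of the 5-methoxycyclohex-4-ene-1,3-dione) | COC1=CC(=O)C=C(O)C1(CCO[Si](C)(C)C(C)(C)C)CCO[Si](C)(C)C(C)(C)C | intermediate
8 | acetone | CC(C)=O | starting material
9 | 6,6-bis(2-{[tert-butyl(dimethyl)silyl]oxy}ethyl)-5-methoxy-2-[2-(pyrrolidin-1-yl)propan-2-yl]cyclohex-4-ene-1,3-dione (Mannich adduct, not isolated) | COC1=CC(=O)C(C(C)(C)N2CCCC2)C(=O)C1(CCO[Si](C)(C)C(C)(C)C)CCO[Si](C)(C)C(C)(C)C | intermediate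
10 | 6,6-bis(2-{[tert-butyl(dimethyl)silyl]oxy}ethyl)-5-methoxy-2-(propan-2-ylidene)cyclohex-4-ene-1,3-dione (tautomer: 3-hydroxy-2-isopropenyl enone) | COC1=CC(=O)C(=C(C)C)C(=O)C1(CCO[Si](C)(C)C(C)(C)C)CCO[Si](C)(C)C(C)(C)C | intermediate
11 | prenyl bromide (1-bromo-3-methylbut-2-ene) | CC(C)=CCBr | starting material
12 | (2R)-6,6-bis(2-{[tert-butyl(dimethyl)silyl]oxy}ethyl)-5-methoxy-2-(3-methylbut-2-en-1-yl)-2-(prop-1-en-2-yl)cyclohex-4-ene-1,3-dione | CC(C)(C)[Si](C)(C)OCCC1(CCO[Si](C)(C)C(C)(C)C)C(=O)[C@](CC=C(C)C)(C(C)=C)C(=O)C=C1OC | intermediate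
13 | (2R)-6,6-bis(2-hydroxyethyl)-5-methoxy-2-(3-methylbut-2-en-1-yl)-2-(prop-1-en-2-yl)cyclohex-4-ene-1,3-dione | OCCC1(CCO)C(=O)[C@](CC=C(C)C)(C(C)=C)C(=O)C=C1OC | intermediate
14 | methyl (triphenylphosphoranylidene)acetate | COC(=O)C=P(c1ccccc1)(c1ccccc1)c1ccccc1 | starting material
15 | 2,2'-[(5R)-2-methoxy-5-(3-methylbut-2-en-1-yl)-4,6-dioxo-5-(prop-1-en-2-yl)cyclohex-2-ene-1,1-diyl]diacetaldehyde (dialdehyde, not isolated) | O=CCC1(CC=O)C(=O)[C@](CC=C(C)C)(C(C)=C)C(=O)C=C1OC | intermediate
16 | dimethyl (2E,2'E)-4,4'-[(5R)-2-methoxy-5-(3-methylbut-2-en-1-yl)-4,6-dioxo-5-(prop-1-en-2-yl)cyclohex-2-ene-1,1-diyl]bis(but-2-enoate) (key-step precursor) | COC(=O)/C=C/CC1(C/C=C/C(=O)OC)C(=O)[C@](CC=C(C)C)(C(C)=C)C(=O)C=C1OC | intermediate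
17 | methyl (2E)-4-[(1R,5S,7S)-4-methoxy-7-(2-methoxy-2-oxoethyl)-8,8-dimethyl-1-(3-methylbut-2-en-1-yl)-2,9-dioxobicyclo[3.3.1]non-3-en-5-yl]but-2-enoate (key-step product, C7 arm exo) | COC(=O)C[C@@H]1C[C@]2(C/C=C/C(=O)OC)C(=O)[C@@](CC=C(C)C)(C(=O)C=C2OC)C1(C)C | intermediate
18 | 2-methylbut-2-ene | CC=C(C)C | starting material
19 | methyl 2-[(1R,5S,7S)-4-methoxy-8,8-dimethyl-1,5-bis(3-methylbut-2-en-1-yl)-2,9-dioxobicyclo[3.3.1]non-3-en-7-yl]acetate | COC(=O)C[C@@H]1C[C@]2(CC=C(C)C)C(=O)[C@@](CC=C(C)C)(C(=O)C=C2OC)C1(C)C | intermediate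
20 | 2-[(1R,5S,7S)-4-methoxy-8,8-dimethyl-1,5-bis(3-methylbut-2-en-1-yl)-2,9-dioxobicyclo[3.3.1]non-3-en-7-yl]acetaldehyde | O=CC[C@@H]1C[C@]2(CC=C(C)C)C(=O)[C@@](CC=C(C)C)(C(=O)C=C2OC)C1(C)C | intermediate
21 | isopropenylmagnesium bromide | CC(=C)[Mg]Br | starting material
22 | (1R,5S,7S)-7-(2-hydroxy-3-methylbut-3-en-1-yl)-4-methoxy-8,8-dimethyl-1,5-bis(3-methylbut-2-en-1-yl)bicyclo[3.3.1]non-3-ene-2,9-dione (both carbinol epimers) | CC(=C)C(O)C[C@@H]1C[C@]2(CC=C(C)C)C(=O)[C@@](CC=C(C)C)(C(=O)C=C2OC)C1(C)C | intermediate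
23 | trimethyl orthoacetate | CC(OC)(OC)OC | starting material
24 | mixed orthoester of 22 (1,1-dimethoxyethyl ether of the carbinol; bicycle configured as in 22; not isolated) | CC(=C)C(OC(C)(OC)OC)C[C@@H]1C[C@]2(CC=C(C)C)C(=O)[C@@](CC=C(C)C)(C(=O)C=C2OC)C1(C)C | intermediate
25 | ketene acetal of 22 (1-methoxyvinyl ether of the carbinol; bicycle configured as in 22; not isolated) | CC(=C)C(OC(=C)OC)C[C@@H]1C[C@]2(CC=C(C)C)C(=O)[C@@](CC=C(C)C)(C(=O)C=C2OC)C1(C)C | intermediate
26 | methyl (4E)-6-[(1R,5S,7R)-4-methoxy-8,8-dimethyl-1,5-bis(3-methylbut-2-en-1-yl)-2,9-dioxobicyclo[3.3.1]non-3-en-7-yl]-4-methylhex-4-enoate | COC(=O)CC/C(C)=C/C[C@@H]1C[C@]2(CC=C(C)C)C(=O)[C@@](CC=C(C)C)(C(=O)C=C2OC)C1(C)C | intermediate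
27 | (4E)-6-[(1R,5S,7R)-4-methoxy-8,8-dimethyl-1,5-bis(3-methylbut-2-en-1-yl)-2,9-dioxobicyclo[3.3.1]non-3-en-7-yl]-4-methylhex-4-enal | O=CCC/C(C)=C/C[C@@H]1C[C@]2(CC=C(C)C)C(=O)[C@@](CC=C(C)C)(C(=O)C=C2OC)C1(C)C | intermediate
28 | isopropyltriphenylphosphonium iodide | CC(C)[P+](c1ccccc1)(c1ccccc1)c1ccccc1.[I-] | starting material
29 | (1R,5S,7R)-7-[(2E)-3,7-dimethylocta-2,6-dien-1-yl]-4-methoxy-8,8-dimethyl-1,5-bis(3-methylbut-2-en-1-yl)bicyclo[3.3.1]non-3-ene-2,9-dione | CC(C)=CCC/C(C)=C/C[C@@H]1C[C@]2(CC=C(C)C)C(=O)[C@@](CC=C(C)C)(C(=O)C=C2OC)C1(C)C | intermediate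
30 | 3,4-dihydroxybenzoic acid | OC(=O)c1ccc(O)c(O)c1 | starting material
31 | tert-butyl(dimethyl)silyl 3,4-bis{[tert-butyl(dimethyl)silyl]oxy}benzoate | CC(C)(C)[Si](C)(C)OC(=O)c1ccc(O[Si](C)(C)C(C)(C)C)c(O[Si](C)(C)C(C)(C)C)c1 | intermediate
32 | 3,4-bis{[tert-butyl(dimethyl)silyl]oxy}benzoyl chloride | ClC(=O)c1ccc(O[Si](C)(C)C(C)(C)C)c(O[Si](C)(C)C(C)(C)C)c1 | intermediate
33 | (1S,5S,7R)-3-(3,4-bis{[tert-butyl(dimethyl)silyl]oxy}benzoyl)-7-[(2E)-3,7-dimethylocta-2,6-dien-1-yl]-4-methoxy-8,8-dimethyl-1,5-bis(3-methylbut-2-en-1-yl)bicyclo[3.3.1]non-3-ene-2,9-dione | CC(C)=CCC/C(C)=C/C[C@@H]1C[C@]2(CC=C(C)C)C(=O)[C@@](CC=C(C)C)(C(=O)C(C(=O)c3ccc(O[Si](C)(C)C(C)(C)C)c(O[Si](C)(C)C(C)(C)C)c3)=C2OC)C1(C)C | intermediate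
34 | (1S,5S,7R)-3-(3,4-dihydroxybenzoyl)-7-[(2E)-3,7-dimethylocta-2,6-dien-1-yl]-4-methoxy-8,8-dimethyl-1,5-bis(3-methylbut-2-en-1-yl)bicyclo[3.3.1]non-3-ene-2,9-dione (catechol methyl enol ether, not isolated) | CC(C)=CCC/C(C)=C/C[C@@H]1C[C@]2(CC=C(C)C)C(=O)[C@@](CC=C(C)C)(C(=O)C(C(=O)c3ccc(O)c(O)c3)=C2OC)C1(C)C | intermediate
35 | oblongifolin B, (1S,5S,7R)-3-(3,4-dihydroxybenzoyl)-7-[(2E)-3,7-dimethylocta-2,6-dien-1-yl]-4-hydroxy-8,8-dimethyl-1,5-bis(3-methylbut-2-en-1-yl)bicyclo[3.3.1]non-3-ene-2,9-dione | CC(C)=CCC/C(C)=C/C[C@@H]1C[C@]2(CC=C(C)C)C(=O)[C@@](CC=C(C)C)(C(=O)C(C(=O)c3ccc(O)c(O)c3)=C2O)C1(C)C | target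

**Step count and risks**

Total step count: 19 (17 in the main line, 2 for the aroyl chloride 32).
Longest linear sequence: 17 steps (steps 1–15, 18 and 19, from 1,3-dimethoxybenzene).

Steps most likely to fail:

Step 9. The C8 radical may be lost by 1,2-acyl migration onto C9 or C2 or by reduction before it reaches C7, and part of the hydrogen-atom transfer may go to the prenyl alkene. The fallback changes the acceptor, not the conditions; it sets out from diol 13 and returns at aldehyde 20. Oxidation of 13 as in step 8, followed by Wittig reaction with (triphenylphosphoranylidene)acetaldehyde, would give the bis-enal F1. Enals trap nucleophilic alkyl radicals faster than enoates and are established acceptors in hydrogen-atom-transfer-initiated radical conjugate additions, so the Fe(acac)3/PhSiH3 treatment should close ring B in the same sense and give the aldehyde–enal F2. Cross metathesis of F2 with 2-methylbut-2-ene, as in step 10, would exchange the spare enal for the prenyl group and lead to 20; step 11 is then not needed.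

Step 6. The ammonium ion pair may not discriminate well enough between the two faces of the planar dienolate, and O-prenylation may compete. The fallback sets out from 10 and returns at 12. O-Acylation of 10 with 3-methylbut-2-en-1-yl chloroformate (Et3N, CH2Cl2) would give the prenyl enol carbonate F3 (either enol oxygen may be acylated; both isomers lead to the same ion pair). With Pd2(dba)3·CHCl3 and a C2-symmetric trans-1,2-diaminocyclohexane-derived bisphosphine ligand (antipode chosen for 2R), zerovalent palladium ionises F3 with loss of CO2. The diketonate then attacks the unsubstituted terminus of the π-prenyl complex inside the chiral pocket (decarboxylative asymmetric allylic alkylation). Any O-prenyl ether is re-ionised and funnelled to 12.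

Step 10. The electron-poor, neopentyl-type enoate may enter the metathesis cycle so slowly that catalyst decomposition outruns the exchange. The fallback sets out from 17 and returns at 19. Nucleophilic epoxidation with t-BuOOLi (THF, −20 °C) should attack only the enoate, not the prenyl group or the hindered vinylogous ester, and give the glycidic ester F4. H5IO6 (THF/H2O) would cleave the epoxide to the C5 acetaldehyde F5 and methyl glyoxylate. Wittig olefination of F5 with isopropylidenetriphenylphosphorane, as in step 15, would then give 19.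

**Further compounds**

F1 | step 9 | (2E,2'E)-4,4'-[(5R)-2-methoxy-5-(3-methylbut-2-en-1-yl)-4,6-dioxo-5-(prop-1-en-2-yl)cyclohex-2-ene-1,1-diyl]bis(but-2-enal) | O=C/C=C/CC1(C/C=C/C=O)C(=O)[C@](CC=C(C)C)(C(C)=C)C(=O)C=C1OC
F2 | step 9 | (2E)-4-[4-methoxy-8,8-dimethyl-1-(3-methylbut-2-en-1-yl)-2,9-dioxo-7-(2-oxoethyl)bicyclo[3.3.1]non-3-en-5-yl]but-2-enal (C1, C5 and C7 configured as in 17) | O=CC[C@@H]1C[C@]2(C/C=C/C=O)C(=O)[C@@](CC=C(C)C)(C(=O)C=C2OC)C1(C)C
F3 | step 6 | 4,4-bis(2-{[tert-butyl(dimethyl)silyl]oxy}ethyl)-3-methoxy-5-oxo-6-(prop-1-en-2-yl)cyclohexa-1,3-dien-1-yl 3-methylbut-2-en-1-yl carbonate (or its enol regioisomer) | COC1=CC(OC(=O)OCC=C(C)C)=C(C(C)=C)C(=O)C1(CCO[Si](C)(C)C(C)(C)C)CCO[Si](C)(C)C(C)(C)C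
F4 | step 10 | methyl 3-{[4-methoxy-7-(2-methoxy-2-oxoethyl)-8,8-dimethyl-1-(3-methylbut-2-en-1-yl)-2,9-dioxobicyclo[3.3.1]non-3-en-5-yl]methyl}oxirane-2-carboxylate (bicycle configured as in 17; trans epoxide, both epoxide diastereomers) | COC(=O)C[C@@H]1C[C@]2(CC3OC3C(=O)OC)C(=O)[C@@](CC=C(C)C)(C(=O)C=C2OC)C1(C)C
F5 | step 10 | methyl 2-[4-methoxy-8,8-dimethyl-1-(3-methylbut-2-en-1-yl)-2,9-dioxo-5-(2-oxoethyl)bicyclo[3.3.1]non-3-en-7-yl]acetate (bicycle configured as in 17) | COC(=O)C[C@@H]1C[C@]2(CC=O)C(=O)[C@@](CC=C(C)C)(C(=O)C=C2OC)C1(C)C
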